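**Retrosynthetic overview** (locants C1–C15 follow the germacrane numbering of the target: C1/C2 oxirane, C3 ketone, C4=C5, C6 lactone O–CH, C8 angelate, C10 carbinol, C11–C13 methylene lactone)
1. Target ⇐ C8 angeloylation, desilylation and C3 oxidation of macrocyclic allylic alcohol 26; the 10-membered ring is closed last by intramolecular Ni/Cr (Nozaki–Hiyama–Kishi) coupling C3–C4 of a (Z)-vinyl iodide with a cis-epoxy aldehyde (25).
2. 25 ⇐ cis-α-methylene-γ-lactone 24, from indium Barbier allylation/lactonisation (C6–C7) of (Z)-3-iodobut-2-enal 22 (fragment A) with (Z)-2-(bromomethyl)enoate 18.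
3. 18 ⇐ boron aldol union (C8–C9) of epoxy methyl ketone 6 (fragment C) with enal 12 (fragment B), then chelation-controlled MeMgBr addition to set C10.
4. 6 ⇐ Sharpless epoxidation of cis-butenediol mono-PMB ether; 12 ⇐ Morita–Baylis–Hillman adduct of 2,2-dimethoxyacetaldehyde and methyl acrylate; 22 ⇐ ethyl but-2-ynoate.
5. Ring order: oxirane (step 2) → γ-lactone (step 17) → 10-membered carbocycle (step 19).

Assumption: the target is made as the open 3-keto-10-hydroxy form drawn in the SMILES; a possible transannular 3,10-hemiketal tautomer is not considered.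

**Fragment C**

Step 1
Reactants: 1 (2Z)-but-2-ene-1,4-diol
Product: 2 (2Z)-4-[(4-methoxybenzyl)oxy]but-2-en-1-ol
Conditions: NaH (1 equiv), diol in excess, THF/DMF, 0 °C; PMBCl, Bu4NI (cat.), 0 °C → rt
Reagents that add atoms: 4-methoxybenzyl chloride, COc1ccc(CCl)cc1
Why: Williamson mono-etherification of the symmetric diol (excess diol suppresses the bis-ether) leaves the Z alkene untouched.

Step 2
Reactants: 2 (2Z)-4-[(4-methoxybenzyl)oxy]but-2-en-1-ol
Product: 3 [(2R,3S)-3-{[(4-methoxybenzyl)oxy]methyl}oxiran-2-yl]methanol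
Conditions: Ti(OiPr)4 (10 mol%), D-(−)-diisopropyl tartrate (12 mol%), t-BuOOH, 4 Å molecular sieves, CH2Cl2, −20 °C
Reagents that add atoms: tert-butyl hydroperoxide, CC(C)(C)OO
Why: Katsuki–Sharpless asymmetric epoxidation; the D-tartrate catalyst delivers oxygen to one face of the Z-allylic alcohol and gives the cis-(2R,3S)-oxirane that becomes C1/C2.

Step 3
Reactants: 3 [(2R,3S)-3-{[(4-methoxybenzyl)oxy]methyl}oxiran-2-yl]methanol
Product: 5 1-[(2R,3S)-3-{[(4-methoxybenzyl)oxy]methyl}oxiran-2-yl]ethan-1-ol (both carbinol epimers), via epoxy aldehyde 4 (not isolated)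
Conditions: (COCl)2, DMSO, CH2Cl2, −78 °C; Et3N; then MeMgBr (Et2O), −78 °C; aq. NH4Cl
Reagents that add atoms: methylmagnesium bromide, C[Mg]Br
Why: One-pot Swern oxidation/Grignard addition avoids isolating the labile cis-epoxy aldehyde; the new carbinol centre is removed in the next step.

Step 4
Reactants: 5 1-[(2R,3S)-3-{[(4-methoxybenzyl)oxy]methyl}oxiran-2-yl]ethan-1-ol
Product: 6 1-[(2S,3S)-3-{[(4-methoxybenzyl)oxy]methyl}oxiran-2-yl]ethan-1-one
Conditions: Dess–Martin periodinane, NaHCO3, CH2Cl2, 0 °C → rt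
Reagents that add atoms: none
Why: Dess–Martin oxidation converges both epimers to the cis-epoxy methyl ketone without touching the oxirane or the PMB ether.

**Fragment B**

Step 5
Reactants: 7 2,2-dimethoxyacetaldehyde; 8 methyl acrylate
Product: 9 methyl 3-hydroxy-4,4-dimethoxy-2-methylidenebutanoate (racemic)
Conditions: DABCO, dioxane/H2O (1:1), rt
Reagents that add atoms: none
Why: Morita–Baylis–Hillman reaction; the carbinol centre is destroyed in step 6, so no stereocontrol is needed.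

Step 6
Reactants: 9 methyl 3-hydroxy-4,4-dimethoxy-2-methylidenebutanoate
Product: 10 methyl (2Z)-2-(bromomethyl)-4,4-dimethoxybut-2-enoate
Conditions: NBS, Me2S, CH2Cl2, 0 °C → rt
Reagents that add atoms: N-bromosuccinimide, O=C1CCC(=O)N1Br
Why: Corey–Kim-type bromination with allylic transposition (SN2′) gives the thermodynamically preferred trisubstituted enoate with the acetal carbon trans to the ester.

Step 7
Reactants: 10 methyl (2Z)-2-(bromomethyl)-4,4-dimethoxybut-2-enoate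
Product: 11 methyl (2E)-4,4-dimethoxy-2-{[(4-methoxybenzyl)oxy]methyl}but-2-enoate
Conditions: 4-methoxybenzyl alcohol (3 equiv), Ag2O, 4 Å molecular sieves, CH2Cl2, rt, dark
Reagents that add atoms: 4-methoxybenzyl alcohol, COc1ccc(CO)cc1
Why: Silver-assisted Williamson etherification at the primary allylic carbon keeps the conjugated alkene and its geometry (the descriptor changes only through CIP priorities).

Step 8
Reactants: 11 methyl (2E)-4,4-dimethoxy-2-{[(4-methoxybenzyl)oxy]methyl}but-2-enoate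
Product: 12 methyl (2E)-2-{[(4-methoxybenzyl)oxy]methyl}-4-oxobut-2-enoate
Conditions: p-TsOH·H2O (cat.), acetone/H2O (10:1), rt
Reagents that add atoms: water, O
Why: Acid-catalysed acetal hydrolysis releases the enal; the E isomer (CHO trans to CO2Me) is the stable one, and the PMB ether survives dilute acid.

**Union of B and C, elaboration**

Step 9
Reactants: 6 1-[(2S,3S)-3-{[(4-methoxybenzyl)oxy]methyl}oxiran-2-yl]ethan-1-one; 12 methyl (2E)-2-{[(4-methoxybenzyl)oxy]methyl}-4-oxobut-2-enoate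
Product: 13 methyl (2E,4R)-4-hydroxy-2-{[(4-methoxybenzyl)oxy]methyl}-6-[(2S,3S)-3-{[(4-methoxybenzyl)oxy]methyl}oxiran-2-yl]-6-oxohex-2-enoate
Conditions: (−)-Ipc2BCl, Et3N, Et2O, −78 → −20 °C; then 12, −78 → −20 °C; MeOH, pH 7 buffer, H2O2, 0 °C
Reagents that add atoms: none
Why: Paterson boron aldol; the kinetic boron enolate on the methyl side adds through a chair transition state to the re face of the enal under control of the isopinocampheyl ligands, setting C8 as R.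

Step 10
Reactants: 13 methyl (2E,4R)-4-hydroxy-2-{[(4-methoxybenzyl)oxy]methyl}-6-[(2S,3S)-3-{[(4-methoxybenzyl)oxy]methyl}oxiran-2-yl]-6-oxohex-2-enoate
Product: 14 methyl (2E,4R)-4-[(tert-butyldimethylsilyl)oxy]-2-{[(4-methoxybenzyl)oxy]methyl}-6-[(2S,3S)-3-{[(4-methoxybenzyl)oxy]methyl}oxiran-2-yl]-6-oxohex-2-enoate
Conditions: TBSOTf, 2,6-lutidine, CH2Cl2, −78 °C
Reagents that add atoms: tert-butyldimethylsilyl triflate, CC(C)(C)[Si](C)(C)OS(=O)(=O)C(F)(F)F
Why: Silylation blocks retro-aldol and elimination, and gives a non-chelating C8 substituent for steps 11 and 17.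

Step 11
Reactants: 14 methyl (2E,4R)-4-[(tert-butyldimethylsilyl)oxy]-2-{[(4-methoxybenzyl)oxy]methyl}-6-[(2S,3S)-3-{[(4-methoxybenzyl)oxy]methyl}oxiran-2-yl]-6-oxohex-2-enoate
Product: 16 methyl (2E,4R,6R)-4-[(tert-butyldimethylsilyl)oxy]-2-{[(4-methoxybenzyl)oxy]methyl}-6-[(2S,3S)-3-{[(4-methoxybenzyl)oxy]methyl}oxiran-2-yl]-6-[(triethylsilyl)oxy]hept-2-enoate, via bromomagnesium alkoxide 15 (not isolated)
Conditions: MeMgBr (1.3 equiv), CH2Cl2/Et2O, −78 °C; then TESOTf, 2,6-lutidine, −78 → 0 °C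
Reagents that add atoms: methylmagnesium bromide, C[Mg]Br; triethylsilyl triflate, CC[Si](CC)(CC)OS(=O)(=O)C(F)(F)F
Why: Cram-chelate Grignard addition; Mg bridges the ketone and oxirane oxygens and methyl adds from the face away from the oxirane C2 arm, setting C10 as R (ketone far faster than the hindered enoate), and the alkoxide is trapped in situ.

Step 12
Reactants: 16 methyl (2E,4R,6R)-4-[(tert-butyldimethylsilyl)oxy]-2-{[(4-methoxybenzyl)oxy]methyl}-6-[(2S,3S)-3-{[(4-methoxybenzyl)oxy]methyl}oxiran-2-yl]-6-[(triethylsilyl)oxy]hept-2-enoate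
Product: 17 methyl (2E,4R,6R)-4-[(tert-butyldimethylsilyl)oxy]-2-(hydroxymethyl)-6-[(2S,3S)-3-(hydroxymethyl)oxiran-2-yl]-6-[(triethylsilyl)oxy]hept-2-enoate
Conditions: DDQ (2.5 equiv), CH2Cl2/pH 7 buffer, 0 °C → rt
Reagents that add atoms: none
Why: Oxidative cleavage removes both PMB ethers in one operation and is orthogonal to the silyl ethers, the oxirane and the enoate.

Step 13
Reactants: 17 methyl (2E,4R,6R)-4-[(tert-butyldimethylsilyl)oxy]-2-(hydroxymethyl)-6-[(2S,3S)-3-(hydroxymethyl)oxiran-2-yl]-6-[(triethylsilyl)oxy]hept-2-enoate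
Product: 18 methyl (2Z,4R,6R)-2-(bromomethyl)-4-[(tert-butyldimethylsilyl)oxy]-6-[(2S,3S)-3-(hydroxymethyl)oxiran-2-yl]-6-[(triethylsilyl)oxy]hept-2-enoate
Conditions: NBS, Me2S, CH2Cl2, −30 → 0 °C
Reagents that add atoms: N-bromosuccinimide, O=C1CCC(=O)N1Br
Why: Corey–Kim halogenation converts only the allylic alcohol to the bromide (the non-allylic alkoxysulfonium salt reverts to the C3 alcohol on work-up); alkene geometry is unchanged.

**Fragment A**

Step 14
Reactants: 19 ethyl but-2-ynoate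
Product: 20 ethyl (2Z)-3-iodobut-2-enoate
Conditions: NaI, AcOH, 115 °C
Reagents that add atoms: sodium iodide, [Na+].[I-]
Why: Conjugate anti-hydroiodination of the ynoate gives the Z iodoenoate that fixes the 4Z geometry.

Step 15
Reactants: 20 ethyl (2Z)-3-iodobut-2-enoate
Product: 21 (2Z)-3-iodobut-2-en-1-ol
Conditions: i-Bu2AlH (2.2 equiv), CH2Cl2, −78 → 0 °C; aq. potassium sodium tartrate
Reagents that add atoms: none
Why: 1,2-Reduction of the enoate to the allylic alcohol leaves the vinyl iodide and its geometry intact.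

Step 16
Reactants: 21 (2Z)-3-iodobut-2-en-1-ol
Product: 22 (2Z)-3-iodobut-2-enal
Conditions: MnO2, CH2Cl2, rt, dark; used at once
Reagents that add atoms: none
Why: Neutral allylic oxidation gives the enal without Z→E isomerisation.

**Union with A and endgame**

Step 17
Reactants: 18 methyl (2Z,4R,6R)-2-(bromomethyl)-4-[(tert-butyldimethylsilyl)oxy]-6-[(2S,3S)-3-(hydroxymethyl)oxiran-2-yl]-6-[(triethylsilyl)oxy]hept-2-enoate; 22 (2Z)-3-iodobut-2-enal
Product: 24 (4S,5R)-4-{(1R,3R)-1-[(tert-butyldimethylsilyl)oxy]-3-[(2S,3S)-3-(hydroxymethyl)oxiran-2-yl]-3-[(triethylsilyl)oxy]butyl}-5-[(1Z)-2-iodoprop-1-en-1-yl]-3-methylideneoxolan-2-one (cis-lactone), via hydroxy ester 23 (not isolated)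
Conditions: indium powder, THF/H2O, rt; then PPTS (cat.), toluene, 40 °C
Reagents that add atoms: none
Why: Barbier allylation/lactonisation (Dreiding–Schmidt); the Z-allylindium reacts through a chair transition state (syn adduct, hence cis-lactone) on the alkene face anti to the C9 chain of the A(1,3)-minimised C8 silyl ether conformer, setting C6 and C7.

Step 18
Reactants: 24 (4S,5R)-4-{(1R,3R)-1-[(tert-butyldimethylsilyl)oxy]-3-[(2S,3S)-3-(hydroxymethyl)oxiran-2-yl]-3-[(triethylsilyl)oxy]butyl}-5-[(1Z)-2-iodoprop-1-en-1-yl]-3-methylideneoxolan-2-one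
Product: 25 (4S,5R)-4-{(1R,3R)-1-[(tert-butyldimethylsilyl)oxy]-3-[(2S,3R)-3-formyloxiran-2-yl]-3-[(triethylsilyl)oxy]butyl}-5-[(1Z)-2-iodoprop-1-en-1-yl]-3-methylideneoxolan-2-one
Conditions: Dess–Martin periodinane, NaHCO3, CH2Cl2, 0 °C → rt
Reagents that add atoms: none
Why: Buffered Dess–Martin oxidation of the only free hydroxyl gives the cis-epoxy aldehyde without epimerisation.

Step 19
Reactants: 25 (4S,5R)-4-{(1R,3R)-1-[(tert-butyldimethylsilyl)oxy]-3-[(2S,3R)-3-formyloxiran-2-yl]-3-[(triethylsilyl)oxy]butyl}-5-[(1Z)-2-iodoprop-1-en-1-yl]-3-methylideneoxolan-2-one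
Product: 26 (1S,2S,4Z,6S,7S,8R,10R)-8-[(tert-butyldimethylsilyl)oxy]-1,2-epoxy-3-hydroxy-10-[(triethylsilyl)oxy]germacra-4,11(13)-dien-6,12-olide (C3 epimers)
Conditions: CrCl2 (10 equiv), NiCl2 (cat.), DMSO/THF, rt, 0.002 M, slow addition
Reagents that add atoms: none
Why: Intramolecular Nozaki–Hiyama–Kishi coupling; the alkenyl chromium species formed with retention of the Z geometry adds only to the aldehyde and closes the 10-membered ring, and the C3 configuration is irrelevant.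

Step 20
Reactants: 26 (1S,2S,4Z,6S,7S,8R,10R)-8-[(tert-butyldimethylsilyl)oxy]-1,2-epoxy-3-hydroxy-10-[(triethylsilyl)oxy]germacra-4,11(13)-dien-6,12-olide
Product: 27 (1S,2R,4Z,6S,7S,8R,10R)-8-[(tert-butyldimethylsilyl)oxy]-1,2-epoxy-3-oxo-10-[(triethylsilyl)oxy]germacra-4,11(13)-dien-6,12-olide
Conditions: Dess–Martin periodinane, NaHCO3, CH2Cl2, 0 °C
Reagents that add atoms: none
Why: Dess–Martin oxidation converges both allylic alcohol epimers to the epoxy enone.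

Step 21
Reactants: 27 (1S,2R,4Z,6S,7S,8R,10R)-8-[(tert-butyldimethylsilyl)oxy]-1,2-epoxy-3-oxo-10-[(triethylsilyl)oxy]germacra-4,11(13)-dien-6,12-olide
Product: 28 (1S,2R,4Z,6S,7R,8R,10R)-1,2-epoxy-8,10-dihydroxy-3-oxogermacra-4,11(13)-dien-6,12-olide
Conditions: HF·pyridine, pyridine, THF, 0 °C → rt
Reagents that add atoms: none
Why: Buffered fluoride desilylation removes both silyl ethers under non-basic conditions tolerated by the epoxy enone and the methylene lactone.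

Step 22
Reactants: 29 angelic acid [(2Z)-2-methylbut-2-enoic acid]
Product: 30 (2Z)-2-methylbut-2-enoic 2,4,6-trichlorobenzoic anhydride
Conditions: 2,4,6-trichlorobenzoyl chloride, Et3N, toluene, rt; filtered and used as a solution
Reagents that add atoms: 2,4,6-trichlorobenzoyl chloride, O=C(Cl)c1c(Cl)cc(Cl)cc1Cl
Why: Yamaguchi-type mixed anhydride formation activates angelic acid without the Z→E isomerisation seen with acid chlorides or DMAP.

Step 23
Reactants: 28 (1S,2R,4Z,6S,7R,8R,10R)-1,2-epoxy-8,10-dihydroxy-3-oxogermacra-4,11(13)-dien-6,12-olide; 30 (2Z)-2-methylbut-2-enoic 2,4,6-trichlorobenzoic anhydride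
Product: 31 (1S,2R,4Z,6S,7R,8R,10R)-1,2-epoxy-10-hydroxy-3-oxo-6,12-olidogermacra-4,11(13)-dien-8-yl (2Z)-2-methylbut-2-enoate
Conditions: 30 (excess), Et3N, toluene, 70 °C
Reagents that add atoms: none
Why: The secondary C8 hydroxyl attacks the less hindered angeloyl carbonyl of the mixed anhydride, while the tertiary C10 hydroxyl does not react and no stereocentre is touched.

**Compound list**
1 | (2Z)-but-2-ene-1,4-diol | OC/C=C\CO | starting material
2 | (2Z)-4-[(4-methoxybenzyl)oxy]but-2-en-1-ol | COc1ccc(COC/C=C\CO)cc1 | intermediate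
3 | [(2R,3S)-3-{[(4-methoxybenzyl)oxy]methyl}oxiran-2-yl]methanol | COc1ccc(COC[C@@H]2O[C@@H]2CO)cc1 | intermediate
4 | (2S,3S)-3-{[(4-methoxybenzyl)oxy]methyl}oxirane-2-carbaldehyde (not isolated) | COc1ccc(COC[C@@H]2O[C@@H]2C=O)cc1 | intermediate
5 | 1-[(2R,3S)-3-{[(4-methoxybenzyl)oxy]methyl}oxiran-2-yl]ethan-1-ol (both carbinol epimers) | COc1ccc(COC[C@@H]2O[C@@H]2C(C)O)cc1 | intermediate
6 | 1-[(2S,3S)-3-{[(4-methoxybenzyl)oxy]methyl}oxiran-2-yl]ethan-1-one | COc1ccc(COC[C@@H]2O[C@@H]2C(C)=O)cc1 | intermediate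
7 | 2,2-dimethoxyacetaldehyde | COC(OC)C=O | starting material
8 | methyl acrylate | C=CC(=O)OC | starting material
9 | methyl 3-hydroxy-4,4-dimethoxy-2-methylidenebutanoate (racemic) | C=C(C(=O)OC)C(O)C(OC)OC | intermediate
10 | methyl (2Z)-2-(bromomethyl)-4,4-dimethoxybut-2-enoate | COC(=O)/C(CBr)=C/C(OC)OC | intermediate
11 | methyl (2E)-4,4-dimethoxy-2-{[(4-methoxybenzyl)oxy]methyl}but-2-enoate | COC(=O)/C(COCc1ccc(OC)cc1)=C/C(OC)OC | intermediate
12 | methyl (2E)-2-{[(4-methoxybenzyl)oxy]methyl}-4-oxobut-2-enoate | COC(=O)/C(COCc1ccc(OC)cc1)=C/C=O | intermediate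
13 | methyl (2E,4R)-4-hydroxy-2-{[(4-methoxybenzyl)oxy]methyl}-6-[(2S,3S)-3-{[(4-methoxybenzyl)oxy]methyl}oxiran-2-yl]-6-oxohex-2-enoate | COc1ccc(COC[C@@H]2O[C@@H]2C(=O)C[C@@H](O)/C=C(\COCc2ccc(OC)cc2)C(=O)OC)cc1 | intermediate
14 | 4-O-TBS ether of 13 | COc1ccc(COC[C@@H]2O[C@@H]2C(=O)C[C@@H](O[Si](C)(C)C(C)(C)C)/C=C(\COCc2ccc(OC)cc2)C(=O)OC)cc1 | intermediate
15 | bromomagnesium (6R)-alkoxide from methyl addition to 14 (not isolated) | COc1ccc(COC[C@@H]2O[C@@H]2[C@](C)(O[Mg]Br)C[C@@H](O[Si](C)(C)C(C)(C)C)/C=C(\COCc2ccc(OC)cc2)C(=O)OC)cc1 | intermediate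
16 | methyl (2E,4R,6R)-4-[(tert-butyldimethylsilyl)oxy]-2-{[(4-methoxybenzyl)oxy]methyl}-6-[(2S,3S)-3-{[(4-methoxybenzyl)oxy]methyl}oxiran-2-yl]-6-[(triethylsilyl)oxy]hept-2-enoate | COc1ccc(COC[C@@H]2O[C@@H]2[C@](C)(O[Si](CC)(CC)CC)C[C@@H](O[Si](C)(C)C(C)(C)C)/C=C(\COCc2ccc(OC)cc2)C(=O)OC)cc1 | intermediate
17 | methyl (2E,4R,6R)-4-[(tert-butyldimethylsilyl)oxy]-2-(hydroxymethyl)-6-[(2S,3S)-3-(hydroxymethyl)oxiran-2-yl]-6-[(triethylsilyl)oxy]hept-2-enoate | OC[C@@H]1O[C@@H]1[C@](C)(O[Si](CC)(CC)CC)C[C@@H](O[Si](C)(C)C(C)(C)C)/C=C(\CO)C(=O)OC | intermediate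
18 | methyl (2Z,4R,6R)-2-(bromomethyl)-4-[(tert-butyldimethylsilyl)oxy]-6-[(2S,3S)-3-(hydroxymethyl)oxiran-2-yl]-6-[(triethylsilyl)oxy]hept-2-enoate | OC[C@@H]1O[C@@H]1[C@](C)(O[Si](CC)(CC)CC)C[C@@H](O[Si](C)(C)C(C)(C)C)/C=C(\CBr)C(=O)OC | intermediate
19 | ethyl but-2-ynoate | CC#CC(=O)OCC | starting material
20 | ethyl (2Z)-3-iodobut-2-enoate | CCOC(=O)/C=C(/C)I | intermediate
21 | (2Z)-3-iodobut-2-en-1-ol | OC/C=C(/C)I | intermediate
22 | (2Z)-3-iodobut-2-enal | O=C/C=C(/C)I | intermediate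
23 | methyl (3S,4R,5Z)-3-{(1R,3R)-1-[(tert-butyldimethylsilyl)oxy]-3-[(2S,3S)-3-(hydroxymethyl)oxiran-2-yl]-3-[(triethylsilyl)oxy]butyl}-4-hydroxy-6-iodo-2-methylidenehept-5-enoate (not isolated) | COC(=O)C(=C)[C@@H]([C@@H](O)/C=C(/C)I)[C@H](O[Si](C)(C)C(C)(C)C)C[C@@](C)(O[Si](CC)(CC)CC)[C@H]1O[C@H]1CO | intermediate
24 | (4S,5R)-4-{(1R,3R)-1-[(tert-butyldimethylsilyl)oxy]-3-[(2S,3S)-3-(hydroxymethyl)oxiran-2-yl]-3-[(triethylsilyl)oxy]butyl}-5-[(1Z)-2-iodoprop-1-en-1-yl]-3-methylideneoxolan-2-one | C=C1C(=O)O[C@@H](/C=C(/C)I)[C@H]1[C@H](O[Si](C)(C)C(C)(C)C)C[C@@](C)(O[Si](CC)(CC)CC)[C@H]2O[C@H]2CO | intermediate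
25 | (4S,5R)-4-{(1R,3R)-1-[(tert-butyldimethylsilyl)oxy]-3-[(2S,3R)-3-formyloxiran-2-yl]-3-[(triethylsilyl)oxy]butyl}-5-[(1Z)-2-iodoprop-1-en-1-yl]-3-methylideneoxolan-2-one | C=C1C(=O)O[C@@H](/C=C(/C)I)[C@H]1[C@H](O[Si](C)(C)C(C)(C)C)C[C@@](C)(O[Si](CC)(CC)CC)[C@H]2O[C@H]2C=O | intermediate
26 | (1S,2S,4Z,6S,7S,8R,10R)-8-[(tert-butyldimethylsilyl)oxy]-1,2-epoxy-3-hydroxy-10-[(triethylsilyl)oxy]germacra-4,11(13)-dien-6,12-olide (C3 epimers) | C=C1C(=O)O[C@H]2/C=C(/C)C(O)[C@@H]3O[C@@H]3[C@](C)(O[Si](CC)(CC)CC)C[C@@H](O[Si](C)(C)C(C)(C)C)[C@@H]12 | intermediate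
27 | (1S,2R,4Z,6S,7S,8R,10R)-8-[(tert-butyldimethylsilyl)oxy]-1,2-epoxy-3-oxo-10-[(triethylsilyl)oxy]germacra-4,11(13)-dien-6,12-olide | C=C1C(=O)O[C@H]2/C=C(/C)C(=O)[C@@H]3O[C@@H]3[C@](C)(O[Si](CC)(CC)CC)C[C@@H](O[Si](C)(C)C(C)(C)C)[C@@H]12 | intermediate
28 | (1S,2R,4Z,6S,7R,8R,10R)-1,2-epoxy-8,10-dihydroxy-3-oxogermacra-4,11(13)-dien-6,12-olide | C=C1C(=O)O[C@H]2/C=C(/C)C(=O)[C@@H]3O[C@@H]3[C@](C)(O)C[C@@H](O)[C@@H]12 | intermediate
29 | angelic acid, (2Z)-2-methylbut-2-enoic acid | C/C=C(/C)C(=O)O | starting material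
30 | (2Z)-2-methylbut-2-enoic 2,4,6-trichlorobenzoic anhydride | C/C=C(/C)C(=O)OC(=O)c1c(Cl)cc(Cl)cc1Cl | intermediate
31 | (1S,2R,4Z,6S,7R,8R,10R)-1,2-epoxy-10-hydroxy-3-oxo-6,12-olidogermacra-4,11(13)-dien-8-yl (2Z)-2-methylbut-2-enoate | C=C1C(=O)O[C@H]2/C=C(/C)C(=O)[C@@H]3O[C@@H]3[C@](C)(O)C[C@@H](OC(=O)/C(C)=C\C)[C@@H]12 | target

**Totals**
Total step count: 23.
Longest linear sequence: 15 steps (1–4, 9–13, 17–21, 23); branches: steps 5–8, steps 14–16, step 22.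

**Three steps most likely to fail, with fallbacks**

Step 9 (boron aldol). Reagent control over C8 may be eroded by the chiral epoxy ketone, and the Lewis-acidic boron chloride may attack the oxirane. Fallback: from 6, LiN(i-Pr)2 and Me3SiCl in THF at −78 °C give the trimethylsilyl enol ether F1. F1 is then added to 12 in a catalytic enantioselective Mukaiyama aldol reaction (SiCl4, chiral bisphosphoramide, CH2Cl2, −78 °C), in which the catalyst alone decides the aldehyde face. Aqueous work-up gives 13, where the route is rejoined.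

Step 17 (indium Barbier allylation). The syn selectivity and the face selection by the C8 silyl ether both rest on an allylindium species that can equilibrate. Fallback: from 18, borylation with B2pin2 and Pd2(dba)3 (cat.) in toluene at 50 °C gives the configurationally stable allyl pinacolboronate F2. Sc(OTf)3-catalysed allylboration of 22 with F2 goes through a closed chair transition state and, after work-up, gives hydroxy ester 23. PPTS then lactonises 23 to 24, where the route is rejoined.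

Step 19 (Ni/Cr macrocyclisation). Closure of the strained 10-membered ring competes with dimerisation, and the vinyl iodide geometry could erode. Fallback, setting out from 18: indium Barbier reaction with acrolein in place of 22 gives the vinyl hydroxy ester F3, which lactonises with PPTS to the vinyl lactone F4. Dess–Martin oxidation gives the epoxy aldehyde F5. Intermolecular CrCl2/NiCl2 coupling of F5 with 2-bromopropene gives the isopropenyl carbinol F6. Ring-closing metathesis of F6 (second-generation Hoveyda–Grubbs catalyst, toluene, 80 °C, high dilution) forms C4=C5 and returns to the route at 26.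

**Further compounds**
F1 | step 9 | {1-[(2S,3S)-3-{[(4-methoxybenzyl)oxy]methyl}oxiran-2-yl]ethenyl}oxy(trimethyl)silane | COc1ccc(COC[C@@H]2O[C@@H]2C(=C)O[Si](C)(C)C)cc1
F2 | step 17 | methyl (2E,4R,6R)-4-[(tert-butyldimethylsilyl)oxy]-6-[(2S,3S)-3-(hydroxymethyl)oxiran-2-yl]-2-[(4,4,5,5-tetramethyl-1,3,2-dioxaborolan-2-yl)methyl]-6-[(triethylsilyl)oxy]hept-2-enoate | OC[C@@H]1O[C@@H]1[C@](C)(O[Si](CC)(CC)CC)C[C@@H](O[Si](C)(C)C(C)(C)C)/C=C(\CB2OC(C)(C)C(C)(C)O2)C(=O)OC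
F3 | step 19 | methyl (3S,4S)-3-{(1R,3R)-1-[(tert-butyldimethylsilyl)oxy]-3-[(2S,3S)-3-(hydroxymethyl)oxiran-2-yl]-3-[(triethylsilyl)oxy]butyl}-4-hydroxy-2-methylidenehex-5-enoate | COC(=O)C(=C)[C@@H]([C@@H](O)C=C)[C@H](O[Si](C)(C)C(C)(C)C)C[C@@](C)(O[Si](CC)(CC)CC)[C@H]1O[C@H]1CO
F4 | step 19 | (4S,5S)-4-{(1R,3R)-1-[(tert-butyldimethylsilyl)oxy]-3-[(2S,3S)-3-(hydroxymethyl)oxiran-2-yl]-3-[(triethylsilyl)oxy]butyl}-5-ethenyl-3-methylideneoxolan-2-one | C=C1C(=O)O[C@@H](C=C)[C@H]1[C@H](O[Si](C)(C)C(C)(C)C)C[C@@](C)(O[Si](CC)(CC)CC)[C@H]2O[C@H]2CO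
F5 | step 19 | (4S,5S)-4-{(1R,3R)-1-[(tert-butyldimethylsilyl)oxy]-3-[(2S,3R)-3-formyloxiran-2-yl]-3-[(triethylsilyl)oxy]butyl}-5-ethenyl-3-methylideneoxolan-2-one | C=C1C(=O)O[C@@H](C=C)[C@H]1[C@H](O[Si](C)(C)C(C)(C)C)C[C@@](C)(O[Si](CC)(CC)CC)[C@H]2O[C@H]2C=O
F6 | step 19 | (4S,5S)-4-{(1R,3R)-1-[(tert-butyldimethylsilyl)oxy]-3-[(2S,3S)-3-(1-hydroxy-2-methylprop-2-en-1-yl)oxiran-2-yl]-3-[(triethylsilyl)oxy]butyl}-5-ethenyl-3-methylideneoxolan-2-one (carbinol epimers) | C=C1C(=O)O[C@@H](C=C)[C@H]1[C@H](O[Si](C)(C)C(C)(C)C)C[C@@](C)(O[Si](CC)(CC)CC)[C@H]2O[C@H]2C(O)C(C)=C
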